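**Retrosynthetic overview**

1. Target 17 ⇒ its isomer 12 in one flask: the C8–C8' bond comes from a Ti(III) epoxide-opening/5-exo-trig radical cyclisation (ring 1, O–C7'–C8'–C8–C9), then the C7–O bond from iodine-induced closure of the benzylic carbon by the C9' alkoxide (ring 2).
2. 12 ⇒ allyl ether 11 + 4-iodoguaiacol 3 (Heck); 11 ⇒ epoxy alcohol 9 + allyl bromide 10.
3. 9 ⇒ racemic aryl vinyl carbinol 8 by Sharpless kinetic resolution, which sets C7'; C7' then controls C8', C8 and C7.
4. 8 ⇒ aryl iodide 5 + acrolein 6; 5 ⇒ 3 + prenyl bromide 4; 3 ⇒ guaiacol 2 ⇒ catechol 1 (3 supplies both aryl rings).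

Assumption: the SMILES is read as the (1R,3aS,4R,6aS)-furofuran with both aryl groups exo on the cis-fused bicycle (the mono-O-prenyl ether of the (−)-pinoresinol skeleton); lignan numbering is used (C7–C9 guaiacyl unit, C7'–C9' prenyloxyaryl unit).

**Route**

Step 1
Reactants: 1 catechol (benzene-1,2-diol)
Product: 2 guaiacol (2-methoxyphenol)
Conditions: MeI (0.9 equiv), K2CO3 (1.0 equiv), acetone, reflux
Reagents that add atoms: iodomethane, CI
Why: Williamson mono-O-methylation of the catechol monoanion with a slight deficit of MeI stops largely at the mono-ether, which is separated from unreacted catechol and a little veratrole.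

Step 2
Reactants: 2 guaiacol
Product: 3 4-iodo-2-methoxyphenol
Conditions: NaI (1.0 equiv), NaOH (1.0 equiv), aq. NaOCl (1.0 equiv, slow addition), MeOH, 0 °C; then dil. HCl
Reagents that add atoms: sodium iodide, [Na+].[I-]
Why: Electrophilic aromatic iodination of the phenoxide by hypoiodite made in situ goes para to the phenoxide oxygen, the strongest director on the ring (the minor 6-iodo isomer is removed on purification).

Step 3
Reactants: 3 4-iodo-2-methoxyphenol; 4 prenyl bromide (1-bromo-3-methylbut-2-ene)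
Product: 5 4-iodo-2-methoxy-1-[(3-methylbut-2-en-1-yl)oxy]benzene
Conditions: K2CO3, DMF, rt
Reagents that add atoms: none
Why: Williamson O-alkylation (SN2 of the phenoxide on the primary allylic bromide) installs the prenyl ether of the target at the outset.

Step 4
Reactants: 5 4-iodo-2-methoxy-1-[(3-methylbut-2-en-1-yl)oxy]benzene; 6 acrolein (prop-2-enal)
Product: 8 rac-1-{3-methoxy-4-[(3-methylbut-2-en-1-yl)oxy]phenyl}prop-2-en-1-ol, via arylmagnesium chloride 7 (not isolated)
Conditions: i-PrMgCl·LiCl (1.1 equiv), THF, 0 °C to rt; then acrolein (1.3 equiv), −78 to 0 °C; aq. NH4Cl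
Reagents that add atoms: none
Why: Knochel iodine–magnesium exchange followed by Grignard 1,2-addition to the enal gives the aryl vinyl carbinol, whose new centre (C7') is racemic here and is resolved in step 5.

Step 5
Reactants: 8 rac-1-{3-methoxy-4-[(3-methylbut-2-en-1-yl)oxy]phenyl}prop-2-en-1-ol
Product: 9 (S)-{3-methoxy-4-[(3-methylbut-2-en-1-yl)oxy]phenyl}[(2R)-oxiran-2-yl]methanol
Conditions: Ti(OiPr)4 (0.15 equiv), L-(+)-DIPT (0.20 equiv), t-BuOOH (0.45 equiv, anhydrous), 4 Å MS, CH2Cl2, −20 °C, stopped at ≤45% conversion; chromatography from unreacted (S)-8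
Reagents that add atoms: tert-butyl hydroperoxide, CC(C)(C)OO
Why: Sharpless kinetic resolution (Katsuki–Sharpless epoxidation of a secondary allylic alcohol): with L-(+)-DIPT the (R)-carbinol reacts fast and is epoxidised anti (erythro), so 9 carries C7' in the configuration of the target (the descriptor is S only because the oxirane carbon now outranks the aryl group), and the prenyl alkene is untouched because Ti–tartrate/TBHP epoxidises only allylic alcohols.

Step 6
Reactants: 9 (S)-{3-methoxy-4-[(3-methylbut-2-en-1-yl)oxy]phenyl}[(2R)-oxiran-2-yl]methanol; 10 allyl bromide (3-bromoprop-1-ene)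
Product: 11 (2R)-2-[(S)-{3-methoxy-4-[(3-methylbut-2-en-1-yl)oxy]phenyl}(prop-2-en-1-yloxy)methyl]oxirane
Conditions: NaH (1.1 equiv) added to 9 + allyl bromide (1.5 equiv), n-Bu4NI (cat.), THF/DMF, 0 °C
Reagents that add atoms: none
Why: Williamson etherification in which the alkoxide is generated in the presence of the allylic bromide and trapped faster than it can undergo Payne rearrangement, leaving both stereocentres untouched.

Step 7
Reactants: 11 (2R)-2-[(S)-{3-methoxy-4-[(3-methylbut-2-en-1-yl)oxy]phenyl}(prop-2-en-1-yloxy)methyl]oxirane; 3 4-iodo-2-methoxyphenol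
Product: 12 4-[(1E)-3-{(S)-{3-methoxy-4-[(3-methylbut-2-en-1-yl)oxy]phenyl}[(2R)-oxiran-2-yl]methoxy}prop-1-en-1-yl]-2-methoxyphenol
Conditions: Pd(OAc)2 (5 mol %), n-Bu4NCl (1 equiv), NaHCO3 (2.5 equiv), DMF, 50 °C
Reagents that add atoms: none
Why: Mizoroki–Heck arylation under ligand-free Jeffery conditions puts the aryl group on the terminal alkene carbon and β-hydride elimination of the benzylic hydrogen gives the conjugated (E)-cinnamyl ether, while the trisubstituted prenyl alkene does not insert, the epoxide tolerates bicarbonate and no stereocentre is touched.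

Step 8
Reactants: 12 4-[(1E)-3-{(S)-{3-methoxy-4-[(3-methylbut-2-en-1-yl)oxy]phenyl}[(2R)-oxiran-2-yl]methoxy}prop-1-en-1-yl]-2-methoxyphenol
Product: 17 2-methoxy-4-[(1R,3aS,4R,6aS)-4-{3-methoxy-4-[(3-methylbut-2-en-1-yl)oxy]phenyl}tetrahydro-1H,3H-furo[3,4-c]furan-1-yl]phenol, via aryl trimethylsilyl ether 13 (not isolated), via bis-titanium intermediate 14 (not isolated), via benzylic iodide 15 (not isolated), via silylated furofuran 16 (not isolated)
Conditions: BSA (1.1 equiv), THF, rt, 30 min; then Cp2TiCl (2.3 equiv, from Cp2TiCl2/Zn dust in THF, decanted) added dropwise, THF, rt; then I2 (1.2 equiv), rt to 40 °C; then K2CO3 (cat.), MeOH, rt; aq. Na2S2O3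
Reagents that add atoms: none
Why: Nugent–RajanBabu titanocene(III) epoxide opening gives the secondary β-titanoxy radical at C8', which closes 5-exo-trig onto the styrenyl alkene (the C8–C8' bond) through a Beckwith–Houk chair transition state that puts the C7' aryl group trans to CH2OTi and the two new ring substituents cis, the benzylic radical is then held as the benzyltitanium, and iodine converts it into a benzylic iodide that the titanium alkoxide displaces (SN1-like) to close the cis-fused second ring with the guaiacyl group on the exo face, the transient TMS group only masking the acidic phenol until methanolysis.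

**Compound list**

1 | catechol (benzene-1,2-diol) | Oc1ccccc1O | starting material
2 | guaiacol (2-methoxyphenol) | COc1ccccc1O | intermediate
3 | 4-iodo-2-methoxyphenol | COc1cc(I)ccc1O | intermediate
4 | prenyl bromide (1-bromo-3-methylbut-2-ene) | CC(C)=CCBr | starting material
5 | 4-iodo-2-methoxy-1-[(3-methylbut-2-en-1-yl)oxy]benzene | COc1cc(I)ccc1OCC=C(C)C | intermediate
6 | acrolein (prop-2-enal) | C=CC=O | starting material
7 | {3-methoxy-4-[(3-methylbut-2-en-1-yl)oxy]phenyl}magnesium chloride (LiCl complex) | COc1cc([Mg]Cl)ccc1OCC=C(C)C | intermediate (not isolated)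
8 | rac-1-{3-methoxy-4-[(3-methylbut-2-en-1-yl)oxy]phenyl}prop-2-en-1-ol | C=CC(O)c1ccc(OCC=C(C)C)c(OC)c1 | intermediate
9 | (S)-{3-methoxy-4-[(3-methylbut-2-en-1-yl)oxy]phenyl}[(2R)-oxiran-2-yl]methanol (anti epoxy alcohol) | O[C@H]([C@H]1CO1)c1ccc(OCC=C(C)C)c(OC)c1 | intermediate
10 | allyl bromide (3-bromoprop-1-ene) | C=CCBr | starting material
11 | (2R)-2-[(S)-{3-methoxy-4-[(3-methylbut-2-en-1-yl)oxy]phenyl}(prop-2-en-1-yloxy)methyl]oxirane | C=CCO[C@H]([C@H]1CO1)c1ccc(OCC=C(C)C)c(OC)c1 | intermediate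
12 | 4-[(1E)-3-{(S)-{3-methoxy-4-[(3-methylbut-2-en-1-yl)oxy]phenyl}[(2R)-oxiran-2-yl]methoxy}prop-1-en-1-yl]-2-methoxyphenol | COc1cc(/C=C/CO[C@H]([C@H]2CO2)c2ccc(OCC=C(C)C)c(OC)c2)ccc1O | intermediate
13 | O-trimethylsilyl ether of 12 (phenol masked) | COc1cc(/C=C/CO[C@H]([C@H]2CO2)c2ccc(OCC=C(C)C)c(OC)c2)ccc1O[Si](C)(C)C | intermediate (not isolated)
14 | 2,3-trans-3,4-cis tetrahydrofuran with the C7' aryl at C2, CH2O–TiCp2Cl at C3 and CH(TiCp2Cl)(4-TMSO-3-MeO-phenyl) at C4 (benzylic centre undefined) | COc1cc(C([Ti](Cl)(C2C=CC=C2)C2C=CC=C2)[C@@H]2CO[C@@H](c3ccc(OCC=C(C)C)c(OC)c3)[C@@H]2CO[Ti](Cl)(C2C=CC=C2)C2C=CC=C2)ccc1O[Si](C)(C)C | intermediate (not isolated)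
15 | the same tetrahydrofuran with CH(I)(4-TMSO-3-MeO-phenyl) at C4, as its chlorotitanocene alkoxide | COc1cc(C(I)[C@@H]2CO[C@@H](c3ccc(OCC=C(C)C)c(OC)c3)[C@@H]2CO[Ti](Cl)(C2C=CC=C2)C2C=CC=C2)ccc1O[Si](C)(C)C | intermediate (not isolated)
16 | O-trimethylsilyl ether of 17 | COc1cc([C@@H]2OC[C@@H]3[C@H]2CO[C@H]3c2ccc(OCC=C(C)C)c(OC)c2)ccc1O[Si](C)(C)C | intermediate (not isolated)
17 | 2-methoxy-4-[(1R,3aS,4R,6aS)-4-{3-methoxy-4-[(3-methylbut-2-en-1-yl)oxy]phenyl}tetrahydro-1H,3H-furo[3,4-c]furan-1-yl]phenol | COc1cc([C@@H]2OC[C@@H]3[C@H]2CO[C@H]3c2ccc(OCC=C(C)C)c(OC)c2)ccc1O | target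

**Step count and risks**

Total steps: 8. Longest linear sequence: 8 (1 → 2 → 3 → 5 → 8 → 9 → 11 → 12 → 17; compound 3 enters a second time in step 7).

The three steps most likely to fail:

Step 8 (titanocene cascade). The risks are reduction of the C8' radical before it cyclises, protonation of the benzyltitanium if silylation is incomplete, iodine reacting with the prenyl alkene, and partial formation of the C7 epimer. The fallback sets out from 12 and comes back at 17; it separates the radical C–C closure from the C–O closure. Unprotected 12 is treated with Cp2TiCl (2.5 equiv) in THF at rt and quenched with dilute aqueous acid, so that the benzyltitanium is protonated and the monocyclic [(2R,3S,4S)-4-(4-hydroxy-3-methoxybenzyl)-2-{3-methoxy-4-[(3-methylbut-2-en-1-yl)oxy]phenyl}oxolan-3-yl]methanol F1 is isolated. Oxidation of F1 with Ag2O in CH2Cl2 at rt gives the p-quinone methide of F1 F2, which is not isolated and closes by 5-exo oxa-Michael addition of its CH2OH group to give 17 with the aryl group exo.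

Step 7 (Heck on an allyl ether). The risks are the enol-ether regioisomer from β-hydride elimination toward oxygen, β-alkoxide elimination, and Pd-mediated loss of the prenyl group. The fallback sets out from 9 and comes back at 12; it fixes the regiochemistry through a boronate. Compound 9 is O-alkylated with propargyl bromide (NaH, THF, 0 °C) to (2R)-2-[(S)-{3-methoxy-4-[(3-methylbut-2-en-1-yl)oxy]phenyl}(prop-2-yn-1-yloxy)methyl]oxirane F3. Zirconium-catalysed hydroboration (pinacolborane, 5 mol % Cp2Zr(H)Cl, CH2Cl2, rt) gives the (E)-alkenyl pinacol boronate F4. Suzuki–Miyaura coupling of F4 with 3 (Pd(dppf)Cl2, K3PO4, THF/H2O, 50 °C) gives 12.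

Step 5 (kinetic resolution). The risks are a modest selectivity factor for a terminal vinyl carbinol and Lewis-acid ionisation of the electron-rich benzylic alcohol. The fallback sets out from 8 and comes back at 9; it resolves enzymatically and epoxidises without a chiral catalyst. Lipase acylation (Novozym 435, vinyl acetate, MTBE, 30 °C) converts the (R)-enantiomer into (R)-1-{3-methoxy-4-[(3-methylbut-2-en-1-yl)oxy]phenyl}prop-2-en-1-yl acetate F5, which is separated from unreacted (S)-8. Methanolysis (K2CO3, MeOH, 0 °C) gives (R)-1-{3-methoxy-4-[(3-methylbut-2-en-1-yl)oxy]phenyl}prop-2-en-1-ol F6. Hydroxyl-directed epoxidation (VO(acac)2 cat., t-BuOOH, CH2Cl2, 0 °C) gives 9 as the major erythro product. The minor threo epimer (S)-{3-methoxy-4-[(3-methylbut-2-en-1-yl)oxy]phenyl}[(2S)-oxiran-2-yl]methanol F7 is removed by chromatography; it could also be carried on, because the oxirane stereocentre becomes the radical centre in step 8.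

**Further compounds**

F1 | step 8 | [(2R,3S,4S)-4-(4-hydroxy-3-methoxybenzyl)-2-{3-methoxy-4-[(3-methylbut-2-en-1-yl)oxy]phenyl}oxolan-3-yl]methanol | COc1cc(C[C@@H]2CO[C@@H](c3ccc(OCC=C(C)C)c(OC)c3)[C@@H]2CO)ccc1O
F2 | step 8 | p-quinone methide of F1 (2-methoxy-4-ylidene-cyclohexa-2,5-dien-1-one, ring stereocentres as in F1) | COC1=CC(=C[C@@H]2CO[C@@H](c3ccc(OCC=C(C)C)c(OC)c3)[C@@H]2CO)C=CC1=O
F3 | step 7 | (2R)-2-[(S)-{3-methoxy-4-[(3-methylbut-2-en-1-yl)oxy]phenyl}(prop-2-yn-1-yloxy)methyl]oxirane | C#CCO[C@H]([C@H]1CO1)c1ccc(OCC=C(C)C)c(OC)c1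
F4 | step 7 | (E)-alkenyl pinacol boronate: 2-[(1E)-3-{(S)-{3-methoxy-4-[(3-methylbut-2-en-1-yl)oxy]phenyl}[(2R)-oxiran-2-yl]methoxy}prop-1-en-1-yl]-4,4,5,5-tetramethyl-1,3,2-dioxaborolane | CC1(C)OB(/C=C/CO[C@H]([C@H]2CO2)c2ccc(OCC=C(C)C)c(OC)c2)OC1(C)C
F5 | step 5 | (R)-1-{3-methoxy-4-[(3-methylbut-2-en-1-yl)oxy]phenyl}prop-2-en-1-yl acetate | C=C[C@@H](OC(C)=O)c1ccc(OCC=C(C)C)c(OC)c1
F6 | step 5 | (R)-1-{3-methoxy-4-[(3-methylbut-2-en-1-yl)oxy]phenyl}prop-2-en-1-ol | C=C[C@@H](O)c1ccc(OCC=C(C)C)c(OC)c1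
F7 | step 5 | (S)-{3-methoxy-4-[(3-methylbut-2-en-1-yl)oxy]phenyl}[(2S)-oxiran-2-yl]methanol (threo epimer of 9) | O[C@H]([C@@H]1CO1)c1ccc(OCC=C(C)C)c(OC)c1
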